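**Plan**

- Numbering: ring C1 (quaternary, bears CH3 and the pyranone carbon Ca), C2=C3(CH3)–C4=C5(CH3), C6 (CH) bearing the chain C7(CH3)=C8H–C9(=O)CH3.
- Cuts, in retrosynthetic order: C7=C8 (enone back to a C7 methyl ketone plus a propynyl unit); the pyranone ring at the Ca–C bond and the ring O–C(OMe) bond (back to a Ca aldehyde plus methyl 2-methyl-3-oxopentanoate); Ca and C7 are then tied through oxygen as a γ-lactone; last, C1–C2 and C5–C6.
- Enabling feature: C2–C5 carry H, CH3, H, CH3 exactly as C3–C6 of 4,6-dimethyl-2-pyrone, and C1(CH3)(Ca) cis to C6(H)(C7) is the ring fusion of an α,γ-dimethylbutenolide. The cyclohexadiene ring is therefore the pyrone/butenolide cycloadduct minus CO2.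
- Forward order: butenolide ring (ring-closing metathesis), carbocycle (Diels–Alder, CO2 loss), lactone opened, pyranone ring closed on Ca, side chain joined at C7 and rearranged.
- Stereochemistry: C7 (S) is bought with (S)-but-3-en-2-ol. It sends the diene to the opposite face, so C1 and C6 (cis, suprafacial) form as one enantiomer, and it is erased on oxidation. The E alkene is the thermodynamic outcome of the last step.

Key step: step 3

Remark: the chain stereocentres created in step 5 and the C7 carbinol created in step 12 are left undefined because all become sp2 later; adduct 6 is written as its endo isomer.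

**Step 1**
Reactants: 1 (S)-but-3-en-2-ol; 2 methacryloyl chloride
Product: 3 (S)-but-3-en-2-yl 2-methylprop-2-enoate
Conditions: Et3N, DMAP (cat.), CH2Cl2, 0 °C to rt
Reagents that add atoms: none
Why: DMAP-catalysed esterification of the secondary alcohol with the acid chloride leaves the C–O bond of the stereocentre untouched, so the (S) configuration is carried over unchanged.

**Step 2**
Reactants: 3 (S)-but-3-en-2-yl 2-methylprop-2-enoate
Product: 4 (S)-3,5-dimethylfuran-2(5H)-one
Conditions: second-generation Grubbs catalyst RuCl2(=CHPh)(PCy3)(H2IMes) (5 mol%), CH2Cl2 (0.01 M), 40 °C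
Reagents that add atoms: none
Why: Ring-closing metathesis of allyl methacrylates to α-methylbutenolides is reliable with this catalyst class, loss of ethene drives closure of the five-membered ring with its trisubstituted alkene, and the allylic stereocentre does not take part.

**Step 3**
Reactants: 4 (S)-3,5-dimethylfuran-2(5H)-one; 5 4,6-dimethyl-2H-pyran-2-one
Product: 7 (3S,3aR,7aS)-3,4,6,7a-tetramethyl-3a,7a-dihydro-2-benzofuran-1(3H)-one, via bridged lactone adduct 6 (not isolated)
Conditions: 5 (3 equiv), CH2Cl2, 1.2 GPa, 40 °C; then toluene, 100 °C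
Reagents that add atoms: none
Why: A concerted, suprafacial normal-demand Diels–Alder reaction joins pyrone C3 to the butenolide α-carbon (C1–C2) and pyrone C6 to the β-carbon (C5–C6), closing the carbocycle by intermolecular [4+2] cycloaddition as a 2-oxabicyclo[2.2.2]octenone (6), and warming then expels the lactone bridge as CO2 in a retro-[4+2] step that leaves the C2=C3–C4=C5 diene. The closest known reaction type is the thermal or high-pressure cycloaddition of 2-pyrones to alkenes with subsequent decarboxylation to cyclohexa-1,3-dienes, combined with the anti-facial addition of dienes to 5-alkylbutenolides. C1 and C6 are created together on one face of the ring alkene, so Ca and C7 are cis by construction, and their absolute sense follows from approach of the pyrone anti to the C7 methyl group of the (S)-butenolide. Regiocontrol is required and should be secured twice over: bonding of the unsubstituted pyrone C3 to the methyl-bearing α-carbon avoids two adjacent fully substituted carbons, and it is the orientation usually found when 2-pyrones add to α,β-unsaturated carbonyl dienophiles (acyl-bearing carbon next to pyrone C3). Endo and exo adducts need not be separated because the centres that distinguish them become sp2 when CO2 leaves. Pressure compensates for the low reactivity of the trisubstituted dienophile, excess pyrone keeps the new diene from meeting unreacted butenolide, and decarboxylation at 100 °C stays below the temperatures at which 1,5-hydrogen shifts of the diene set in.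

**Step 4**
Reactants: 7 cis-fused lactone
Product: 8 (3S,3aR,7aS)-3,4,6,7a-tetramethyl-1,3,3a,7a-tetrahydro-2-benzofuran-1-ol (lactol, both anomers)
Conditions: iBu2AlH (1.1 equiv), CH2Cl2, −78 °C; aq. KNaC4H4O6
Reagents that add atoms: none
Why: Half-reduction of a γ-lactone with iBu2AlH at low temperature stops at the aluminium hemiacetal, so the lactol should be obtained while the diene and the three stereocentres stay untouched.

**Step 5**
Reactants: 8 lactol; 9 methyl 2-methyl-3-oxopentanoate
Product: 12 methyl 5-hydroxy-5-[(1S,6R)-6-[(1S)-1-hydroxyethyl]-1,3,5-trimethylcyclohexa-2,4-dien-1-yl]-2,4-dimethyl-3-oxopentanoate (isomer mixture in the chain), via dilithium dianion of the keto ester 10 (not isolated), via open-chain lithium alkoxide aldehyde 11 (not isolated)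
Conditions: 9 (3.3 equiv), LiN(iPr)2 (6.6 equiv), THF, −78 to 0 °C; then 8, −78 to −20 °C; AcOH, −78 °C
Reagents that add atoms: none
Why: Aldol addition of the β-keto ester dianion through its terminal carbanion to the aldehyde released from the lithium lactolate by ring–chain equilibration forms the Ca–C bond (excess dianion absorbs the lactol proton), and the new chain stereocentres are inconsequential because steps 7 and 8 remove them.

**Step 6**
Reactants: 12 diol keto ester
Product: 13 methyl 5-[(1S,6R)-6-[(1S)-1-(tert-butyldimethylsilyloxy)ethyl]-1,3,5-trimethylcyclohexa-2,4-dien-1-yl]-5-hydroxy-2,4-dimethyl-3-oxopentanoate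
Conditions: TBSCl (1.3 equiv), imidazole, DMF, 0 °C to rt
Reagents that add atoms: tert-butyldimethylsilyl chloride, CC(C)(C)[Si](C)(C)Cl
Why: Silyl ether formation is sterically selective, since the C7 hydroxyl next to a methyl group reacts whereas the Ca hydroxyl wedged between the quaternary C1 and a branched carbon should not.

**Step 7**
Reactants: 13 mono-silyl ether
Product: 14 methyl 5-[(1S,6R)-6-[(1S)-1-(tert-butyldimethylsilyloxy)ethyl]-1,3,5-trimethylcyclohexa-2,4-dien-1-yl]-2,4-dimethyl-3,5-dioxopentanoate
Conditions: Dess–Martin periodinane (1.5 equiv), pyridine, CH2Cl2, 0 °C to rt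
Reagents that add atoms: none
Why: Dess–Martin oxidation converts the hindered β-hydroxy ketone into the 3,5-dioxo ester under buffered conditions that the diene and the silyl ether tolerate.

**Step 8**
Reactants: 14 3,5-dioxo ester
Product: 15 6-[(1S,6R)-6-[(1S)-1-(tert-butyldimethylsilyloxy)ethyl]-1,3,5-trimethylcyclohexa-2,4-dien-1-yl]-4-hydroxy-3,5-dimethyl-2H-pyran-2-one
Conditions: DBU (2 equiv), toluene, rt to 45 °C; aq. citric acid
Reagents that add atoms: none
Why: Base-mediated cyclisation of a 3,5-dioxo ester (the enolate oxygen on Ca attacks the ester with loss of methanol) is the standard entry to 4-hydroxy-2-pyrones, and with C7 still a silyl ether there is no acidic proton at C6 for DBU to remove.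

**Step 9**
Reactants: 15 4-hydroxy-2-pyrone
Product: 17 6-[(1S,6R)-6-[(1S)-1-(tert-butyldimethylsilyloxy)ethyl]-1,3,5-trimethylcyclohexa-2,4-dien-1-yl]-2-methoxy-3,5-dimethyl-4H-pyran-4-one, via hydroxymethoxypyrylium triflate 16 (not isolated)
Conditions: MeOTf (1.5 equiv), CH2Cl2, 0 °C to rt; then aq. NaHCO3
Reagents that add atoms: methyl trifluoromethanesulfonate, COS(=O)(=O)C(F)(F)F
Why: O-Methylation of the neutral 4-hydroxy-2-pyrone with a hard methylating agent occurs at the more nucleophilic lactone carbonyl oxygen, and deprotonation of the resulting pyrylium salt should give the 2-methoxy-4-pyranone regioisomer.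

**Step 10**
Reactants: 17 silyl-protected methoxypyranone
Product: 18 6-[(1S,6R)-6-[(1S)-1-hydroxyethyl]-1,3,5-trimethylcyclohexa-2,4-dien-1-yl]-2-methoxy-3,5-dimethyl-4H-pyran-4-one
Conditions: HF·pyridine, pyridine, THF, 0 °C to rt
Reagents that add atoms: none
Why: Fluoride-mediated desilylation with buffered HF·pyridine frees the C7 alcohol without exposing the methoxypyranone or the diene to strong acid or base.

**Step 11**
Reactants: 18 C7 alcohol
Product: 19 6-[(1S,6R)-6-acetyl-1,3,5-trimethylcyclohexa-2,4-dien-1-yl]-2-methoxy-3,5-dimethyl-4H-pyran-4-one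
Conditions: Dess–Martin periodinane (1.5 equiv), pyridine, CH2Cl2, 0 °C
Reagents that add atoms: none
Why: Dess–Martin oxidation gives the methyl ketone under buffered conditions that avoid enolisation towards C6, so the β,γ-unsaturated ketone should keep its C6 configuration and not move into conjugation.

**Step 12**
Reactants: 19 C7 methyl ketone; 20 1-propynylmagnesium bromide
Product: 22 6-[(1S,6R)-6-(2-hydroxypent-3-yn-2-yl)-1,3,5-trimethylcyclohexa-2,4-dien-1-yl]-2-methoxy-3,5-dimethyl-4H-pyran-4-one (both C7 epimers), via propynylcerium dichloride 21 (not isolated)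
Conditions: 20 (3 equiv), CeCl3 (3 equiv, dried), THF, −78 °C; then 19, −78 to −40 °C; aq. NH4Cl
Reagents that add atoms: none
Why: 1,2-Addition of the organocerium reagent CH3C≡CCeCl2 is the method of choice for hindered, enolisable ketones, it suppresses deprotonation at C6 and spares the vinylogous ester carbonyl of the pyranone, and the configuration of the new carbinol is irrelevant because step 13 removes it.

**Step 13**
Reactants: 22 tertiary propargylic alcohol
Product: 24 2-methoxy-3,5-dimethyl-6-[(1S,6S)-1,3,5-trimethyl-6-[(2E)-4-oxopent-2-en-2-yl]cyclohexa-2,4-dien-1-yl]-4H-pyran-4-one, via allenol 23 (not isolated)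
Conditions: ReOCl3(OPPh3)(SMe2) (5 mol%), 1,2-dimethoxyethane, rt to 40 °C
Reagents that add atoms: none
Why: Meyer–Schuster rearrangement with ReOCl3(OPPh3)(SMe2) transposes the hydroxyl from C7 to C9 through a propargyl metal ester and a [3,3] shift, the allenol tautomerises to the enone, and the E isomer (bulky ring trans to acetyl) is expected as the thermodynamic product; an oxo-metal catalyst is chosen over a π-acid because the substrate is also a 3-hydroxy-1,5-enyne.

**Compound list**

1 | (S)-but-3-en-2-ol | C=C[C@H](C)O | starting material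
2 | methacryloyl chloride | CC(=C)C(=O)Cl | starting material
3 | (S)-but-3-en-2-yl 2-methylprop-2-enoate | C=C[C@H](C)OC(=O)C(C)=C | intermediate
4 | (S)-3,5-dimethylfuran-2(5H)-one | O=C1O[C@@H](C)C=C1C | intermediate
5 | 4,6-dimethyl-2H-pyran-2-one | CC1=CC(C)=CC(=O)O1 | starting material
6 | bridged lactone adduct: 2-oxabicyclo[2.2.2]oct-5-en-3-one fused to the γ-lactone (endo isomer; the exo isomer gives the same diene) | O=C1O[C@@H](C)[C@H]2[C@]1(C)[C@H]3C(C)=C[C@]2(C)OC3=O | intermediate
7 | (3S,3aR,7aS)-3,4,6,7a-tetramethyl-3a,7a-dihydro-2-benzofuran-1(3H)-one (cis-fused lactone; 7a = C1, 3a = C6, 3 = C7) | O=C1O[C@@H](C)[C@@H]2C(C)=CC(C)=C[C@]12C | intermediate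
8 | (3S,3aR,7aS)-3,4,6,7a-tetramethyl-1,3,3a,7a-tetrahydro-2-benzofuran-1-ol (both anomers) | OC1O[C@@H](C)[C@@H]2C(C)=CC(C)=C[C@]12C | intermediate
9 | methyl 2-methyl-3-oxopentanoate | CCC(=O)C(C)C(=O)OC | starting material
10 | dilithium dianion (dienolate) of 9 | CC=C(O[Li])C(C)=C(OC)O[Li] | intermediate
11 | (1S,6R)-6-[(1S)-1-(lithiooxy)ethyl]-1,3,5-trimethylcyclohexa-2,4-diene-1-carbaldehyde (open form of the lactolate) | O=C[C@@]1(C)C=C(C)C=C(C)[C@H]1[C@H](C)O[Li] | intermediate
12 | methyl 5-hydroxy-5-[(1S,6R)-6-[(1S)-1-hydroxyethyl]-1,3,5-trimethylcyclohexa-2,4-dien-1-yl]-2,4-dimethyl-3-oxopentanoate | COC(=O)C(C)C(=O)C(C)C(O)[C@@]1(C)C=C(C)C=C(C)[C@H]1[C@H](C)O | intermediate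
13 | C7 tert-butyldimethylsilyl ether of 12 | COC(=O)C(C)C(=O)C(C)C(O)[C@@]1(C)C=C(C)C=C(C)[C@H]1[C@H](C)O[Si](C)(C)C(C)(C)C | intermediate
14 | methyl 5-[(1S,6R)-6-[(1S)-1-(tert-butyldimethylsilyloxy)ethyl]-1,3,5-trimethylcyclohexa-2,4-dien-1-yl]-2,4-dimethyl-3,5-dioxopentanoate | COC(=O)C(C)C(=O)C(C)C(=O)[C@@]1(C)C=C(C)C=C(C)[C@H]1[C@H](C)O[Si](C)(C)C(C)(C)C | intermediate
15 | 6-[(1S,6R)-6-[(1S)-1-(tert-butyldimethylsilyloxy)ethyl]-1,3,5-trimethylcyclohexa-2,4-dien-1-yl]-4-hydroxy-3,5-dimethyl-2H-pyran-2-one | O=c1oc([C@@]2(C)C=C(C)C=C(C)[C@H]2[C@H](C)O[Si](C)(C)C(C)(C)C)c(C)c(O)c1C | intermediate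
16 | 4-hydroxy-2-methoxy-3,5-dimethyl-6-(cyclohexadienyl)pyrylium triflate derived from 15 | COc1[o+]c([C@@]2(C)C=C(C)C=C(C)[C@H]2[C@H](C)O[Si](C)(C)C(C)(C)C)c(C)c(O)c1C.[O-]S(=O)(=O)C(F)(F)F | intermediate
17 | 6-[(1S,6R)-6-[(1S)-1-(tert-butyldimethylsilyloxy)ethyl]-1,3,5-trimethylcyclohexa-2,4-dien-1-yl]-2-methoxy-3,5-dimethyl-4H-pyran-4-one | COc1oc([C@@]2(C)C=C(C)C=C(C)[C@H]2[C@H](C)O[Si](C)(C)C(C)(C)C)c(C)c(=O)c1C | intermediate
18 | 6-[(1S,6R)-6-[(1S)-1-hydroxyethyl]-1,3,5-trimethylcyclohexa-2,4-dien-1-yl]-2-methoxy-3,5-dimethyl-4H-pyran-4-one | COc1oc([C@@]2(C)C=C(C)C=C(C)[C@H]2[C@H](C)O)c(C)c(=O)c1C | intermediate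
19 | 6-[(1S,6R)-6-acetyl-1,3,5-trimethylcyclohexa-2,4-dien-1-yl]-2-methoxy-3,5-dimethyl-4H-pyran-4-one | COc1oc([C@@]2(C)C=C(C)C=C(C)[C@H]2C(C)=O)c(C)c(=O)c1C | intermediate
20 | 1-propynylmagnesium bromide (THF solution) | CC#C[Mg]Br | starting material
21 | prop-1-ynylcerium dichloride | CC#C[Ce](Cl)Cl | intermediate
22 | 6-[(1S,6R)-6-(2-hydroxypent-3-yn-2-yl)-1,3,5-trimethylcyclohexa-2,4-dien-1-yl]-2-methoxy-3,5-dimethyl-4H-pyran-4-one (C7 epimers) | COc1oc([C@@]2(C)C=C(C)C=C(C)[C@H]2C(C)(O)C#CC)c(C)c(=O)c1C | intermediate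
23 | 6-[(1S,6S)-6-(4-hydroxypenta-2,3-dien-2-yl)-1,3,5-trimethylcyclohexa-2,4-dien-1-yl]-2-methoxy-3,5-dimethyl-4H-pyran-4-one (allenol) | COc1oc([C@@]2(C)C=C(C)C=C(C)[C@H]2C(C)=C=C(C)O)c(C)c(=O)c1C | intermediate
24 | 2-methoxy-3,5-dimethyl-6-[(1S,6S)-1,3,5-trimethyl-6-[(2E)-4-oxopent-2-en-2-yl]cyclohexa-2,4-dien-1-yl]-4H-pyran-4-one | COc1oc([C@@]2(C)C=C(C)C=C(C)[C@H]2/C(C)=C/C(C)=O)c(C)c(=O)c1C | target

**Count and risks**

Total steps: 13. Longest linear sequence: 13 steps (1 to 24).

Step 3 (cycloaddition and CO2 loss). What may go wrong: the pyrone may not engage the trisubstituted butenolide at all, adduct 6 may revert to its components faster than it loses CO2, or the orientation of the two partners may not be controlled. The fallback sets out from 4 and returns at 7, replacing the pyrone by an acyclic 1-silyloxy diene. (E)-2-Methylpent-2-enal is silylated (Me3SiCl, Et3N, ZnCl2, benzene, 40 °C) to (1E,3E)-2-methyl-1-(trimethylsilyloxy)penta-1,3-diene F1. Its Diels–Alder reaction with 4 (toluene, 110 °C, or 1.2 GPa at rt) should give the 7-(trimethylsilyloxy)-3a,4,7,7a-tetrahydro lactone F2, with the oxygenated diene terminus bonded to C1 and the diene again anti to the C7 methyl group. Catalytic p-TsOH in benzene then ionises the allylic C2–O bond. The resulting allyl cation has a β-hydrogen only on C5, so loss of Me3SiOH should lead to 7.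

Step 5 (dianion aldol on the lactol). What may go wrong: the lactolate may stay closed and simply be deprotonated so that no C–C bond forms, or the adduct may lactonise; poor discrimination of the two hydroxyls in step 6 would compound this. The fallback sets out from 7 and returns at 13, unmasking the aldehyde with the C7 oxygen already protected. Aminolysis of 7 with Me2AlN(OMe)Me (from AlMe3 and MeNH(OMe)·HCl, CH2Cl2, 0 °C to rt) gives the hydroxy Weinreb amide F3. This is silylated at once (TBSOTf, 2,6-lutidine, −78 °C) to the silyl ether F4. Reduction with iBu2AlH (THF, −78 °C) gives the aldehyde F5. Addition of dianion 10 to F5 (THF, −78 °C) gives 13 directly, so step 6 is not needed.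

Step 13 (Meyer–Schuster rearrangement). What may go wrong: dehydration of the tertiary carbinol to an enyne, ionisation-driven reactions with the neighbouring diene, or formation of an E/Z mixture that does not equilibrate. The fallback sets out from 19 and returns at 24, using an allylic instead of a propargylic transposition. Addition of 1-propenylmagnesium bromide premixed with CeCl3 (THF, −78 °C) to 19 gives the tertiary allylic alcohol F6. Babler–Dauben oxidative transposition with pyridinium chlorochromate C5H5NH[CrO3Cl] buffered with NaOAc (CH2Cl2, rt) passes through the chromate ester and a [3,3] shift of oxygen to C9, followed by oxidation to enone 24. The E isomer is again favoured thermodynamically.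

**Further compounds**

F1 | step 3 | (1E,3E)-2-methyl-1-(trimethylsilyloxy)penta-1,3-diene | C/C=C/C(C)=C/O[Si](C)(C)C
F2 | step 3 | 3,4,6,7a-tetramethyl-7-(trimethylsilyloxy)-3a,4,7,7a-tetrahydro-2-benzofuran-1(3H)-one, C3, C3a and C7a as in 7, epimers at C4 and C7 | O=C1O[C@@H](C)[C@@H]2C(C)C=C(C)C(O[Si](C)(C)C)[C@]12C
F3 | step 5 | (1S,6R)-6-[(1S)-1-hydroxyethyl]-N-methoxy-N,1,3,5-tetramethylcyclohexa-2,4-diene-1-carboxamide | CON(C)C(=O)[C@@]1(C)C=C(C)C=C(C)[C@H]1[C@H](C)O
F4 | step 5 | tert-butyldimethylsilyl ether of F3 | CON(C)C(=O)[C@@]1(C)C=C(C)C=C(C)[C@H]1[C@H](C)O[Si](C)(C)C(C)(C)C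
F5 | step 5 | (1S,6R)-6-[(1S)-1-(tert-butyldimethylsilyloxy)ethyl]-1,3,5-trimethylcyclohexa-2,4-diene-1-carbaldehyde | O=C[C@@]1(C)C=C(C)C=C(C)[C@H]1[C@H](C)O[Si](C)(C)C(C)(C)C
F6 | step 13 | 6-[(1S,6R)-6-(2-hydroxypent-3-en-2-yl)-1,3,5-trimethylcyclohexa-2,4-dien-1-yl]-2-methoxy-3,5-dimethyl-4H-pyran-4-one (isomer mixture) | COc1oc([C@@]2(C)C=C(C)C=C(C)[C@H]2C(C)(O)C=CC)c(C)c(=O)c1C
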